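The seven-membered ring of the hexahydroazulene core is cut at C4–C5 and C8–C8a (azulene numbering). C4–C3a–C8a is a three-carbon unit already carried by the cyclopentane and oxygenated at C4; C5–C8 is a four-carbon methyl vinyl ketone unit whose carbonyl carbon becomes C6. Both bonds, the quaternary centre C8a and the C4 oxygen arise in one Brook-rearrangement-mediated (3+4) annulation (addition, silyl shift, cyclopropanation, anionic oxy-Cope) of a dienolate with a cyclopentenyl acylsilane. The precursor is a bicyclic acylsilane whose silicon is also bound to the tertiary alkoxide; it comes from (S)-terpinen-4-ol by ozonolytic ring cleavage and aldol re-closure, and its O–Si–O tether steers the facial selectivity.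

Key step: step 6

Numbering: all bicyclic carbocycles use the azulene numbering of the target (C3 carbinol with isopropyl, C3a ring-fusion CH, C4 ester carbon, C5=C6 alkene, C8a quaternary carbon).
Assumption: (S)-(+)-terpinen-4-ol of high enantiomeric purity is taken as purchasable; commercial material may need enantiomeric enrichment first.

Step 1
Reactants: 1 (S)-(+)-terpinen-4-ol
Product: 2 triethyl{[(1S)-4-methyl-1-(propan-2-yl)cyclohex-3-en-1-yl]oxy}silane
Conditions: Et3SiOTf, 2,6-lutidine, CH2Cl2, −78 → 0 °C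
Reagents that add atoms: triethylsilyl trifluoromethanesulfonate, CC[Si](CC)(CC)OS(=O)(=O)C(F)(F)F
Why: Silyl triflate/lutidine silylation of a tertiary alcohol; the ether prevents retro-aldol cleavage and dehydration of the β-oxygenated aldehyde that the next two steps pass through.

Step 2
Reactants: 2 triethylsilyl ether of terpinen-4-ol
Product: 3 (3S)-6-oxo-3-(propan-2-yl)-3-[(triethylsilyl)oxy]heptanal
Conditions: O3, CH2Cl2, −78 °C; then Me2S, −78 → 20 °C
Reagents that add atoms: ozone, [O-][O+]=O
Why: Ozonolysis with reductive work-up cleaves the only C=C bond (ring C–C cleavage) to the 1,6-keto aldehyde and leaves the silyl ether and the carbinol stereocentre untouched.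

Step 3
Reactants: 3 keto aldehyde
Product: 5 (5R)-5-hydroxy-2-methyl-5-(propan-2-yl)cyclopent-1-ene-1-carbaldehyde, via silyl ether enal 4 (not isolated)
Conditions: piperidine (0.3 equiv), AcOH (0.3 equiv), toluene, 60 °C; then HF·pyridine, THF, 0 → 20 °C
Reagents that add atoms: none
Why: Enamine-mediated intramolecular aldol condensation (aldehyde enamine onto the methyl ketone, 5-exo-trig) gives the 2-methylcyclopent-1-enecarbaldehyde, as with the classical limonene-derived keto aldehyde, and HF then frees the tertiary alcohol needed as the anchor for silicon.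

Step 4
Reactants: 5 hydroxy enal
Product: 7 (6aR)-4-methyl-2,2-diphenyl-6a-(propan-2-yl)-3,5,6,6a-tetrahydro-2H-cyclopenta[d][1,2]oxasilol-3-ol, via aminosilyl carbinol 6 (not isolated)
Conditions: (Et2N)Ph2SiLi (2.1 equiv, from (Et2N)Ph2SiCl and Li, THF, 0 °C), THF, −78 °C; then AcOH (3 equiv), −78 → 20 °C
Reagents that add atoms: (diethylamino)diphenylsilyllithium, CCN(CC)[Si]([Li])(c1ccccc1)c1ccccc1
Why: 1,2-addition of a silyllithium to the aldehyde gives the α-silyl carbinol (with lithium in THF at −78 °C the C-silyl alkoxide is the favoured side of the Brook equilibrium), and on protonation the tertiary hydroxyl displaces diethylamine from silicon in a five-membered ring closure (aminosilane alcoholysis); the new carbinol centre forms as a mixture that step 5 removes.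

Step 5
Reactants: 7 cyclic α-silyl carbinol
Product: 8 (6aR)-4-methyl-2,2-diphenyl-6a-(propan-2-yl)-6,6a-dihydro-2H-cyclopenta[d][1,2]oxasilol-3(5H)-one
Conditions: (COCl)2, DMSO, CH2Cl2, −78 °C; then Et3N, −78 → −20 °C
Reagents that add atoms: none
Why: Swern oxidation is the standard conversion of α-hydroxysilanes into acylsilanes and leaves the Si–O ring and the tetrasubstituted alkene untouched.

Step 6
Reactants: 8 cyclic acylsilane; 9 2-(trimethylsilyloxy)buta-1,3-diene
Product: 12 (3R,8aR)-8a-methyl-3,4-[(diphenylsilanediyl)bis(oxy)]-3-(propan-2-yl)-2,3,5,7,8,8a-hexahydroazulen-6(1H)-one, via lithium buta-1,3-dien-2-olate 10 (not isolated), via lithium divinylcyclopropanolate 11 (not isolated)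
Conditions: 9 (1.2 equiv), MeLi (1.15 equiv), THF, 0 °C; then 8, THF, −80 → −20 °C; then AcOH, −80 °C
Reagents that add atoms: none
Why: Dienolate 10 adds through its CH2 terminus to the acylsilane carbonyl of 8 (C4–C5), the α-silyl alkoxide undergoes 1,2-Brook rearrangement that expands the oxasilole to a six-membered 1,3-dioxa-2-silacyclohexene, and the allylic carbanion closes on the enone carbonyl (3-exo-trig) to the cis-1,2-divinylcyclopropanolate 11; anionic oxy-Cope rearrangement through the boat transition state then forms C8–C8a and the seven-membered ring by [3,3] ring expansion. The closest known reaction is the Brook-rearrangement-mediated (3+4) annulation of alkenoylsilanes with lithium dienolates of alkenyl methyl ketones, here applied to a β,β-disubstituted acylsilane whose silicon is tethered to the C3 oxygen. Regiochemistry follows from the polarity of the partners (enolate carbon to acyl carbon, vinyl terminus to the β-carbon), so the silyl enol ether oxygen sits at C4 and the ketone at C6. The only stereocentre formed that survives, quaternary C8a, is controlled by C3 through the O–Si–O bridge: the dioxasilacyclohexene should stay chair-like in the boat transition state, which holds the C4 oxygen on the face of the C3 oxygen and puts the breaking cyclopropane bond and the incoming vinyl terminus on the isopropyl face, so the new C8–C8a bond is cis to isopropyl and the methyl group cis to the C3 oxygen. The step needs this facial selectivity and 1,2- instead of 1,4-addition; the tether should secure the first and the fully substituted β-carbon the second.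

Step 7
Reactants: 12 silylene-bridged ketone
Product: 13 (3R,8aR)-8a-methyl-3,4-[(diphenylsilanediyl)bis(oxy)]-3-(propan-2-yl)-1,2,3,7,8,8a-hexahydroazulen-6-yl trifluoromethanesulfonate
Conditions: KN(SiMe3)2, THF, −78 °C; then PhNTf2, −78 → 0 °C
Reagents that add atoms: N-phenylbis(trifluoromethanesulfonimide), O=S(=O)(N(c1ccccc1)S(=O)(=O)C(F)(F)F)C(F)(F)F
Why: Deprotonation occurs at C5, whose protons are activated by both the ketone and the enol ether double bond, and O-triflation of the linear dienolate fixes the future alkene at C5=C6 without any equilibration.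

Step 8
Reactants: 13 dienyl triflate
Product: 15 (3R,3aR,8aS)-3-hydroxy-6,8a-dimethyl-3-(propan-2-yl)-2,3,3a,7,8,8a-hexahydroazulen-4(1H)-one, via silylene dienol ether 14 (not isolated)
Conditions: MeZnCl, Pd(PPh3)4 (5 mol %), THF, 25 °C; then Et3N·3HF, THF, 0 °C; then DBU (0.1 equiv), 25 °C
Reagents that add atoms: methylzinc chloride, C[Zn]Cl
Why: Negishi coupling of the enol triflate installs the C6 methyl group; fluoride then cleaves both Si–O bonds, the freed C4 enol is protonated at C3a to the conjugated enone, and base equilibration at C3a should favour the trans-fused ketone, which keeps the seven-membered ring trans to the isopropyl group and allows an O–H···O=C hydrogen bond.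

Step 9
Reactants: 15 β-hydroxy enone
Product: 16 (3R,3aS,4S,8aS)-6,8a-dimethyl-3-(propan-2-yl)-1,2,3,3a,4,7,8,8a-octahydroazulene-3,4-diol
Conditions: Me4NBH(OAc)3, MeCN/AcOH (1:1), −30 → 0 °C
Reagents that add atoms: none
Why: Hydroxyl-directed triacetoxyborohydride reduction (Saksena–Evans type): boron bound to the 3-OH, which is cis to the C4 carbonyl carbon on the five-membered ring, delivers hydride intramolecularly to the carbonyl face on the side of that hydroxyl, giving the anti-1,3-diol with the 4-OH trans to the 3-OH, and the reagent is 1,2-selective on the enone.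

Step 10
Reactants: 16 diol; 17 4-methoxybenzoyl chloride
Product: 18 (3R,3aS,4S,8aS)-3-hydroxy-6,8a-dimethyl-3-(propan-2-yl)-1,2,3,3a,4,7,8,8a-octahydroazulen-4-yl 4-methoxybenzoate
Conditions: pyridine, DMAP (0.1 equiv), CH2Cl2, 0 → 20 °C
Reagents that add atoms: none
Why: DMAP-catalysed acylation esterifies the secondary allylic alcohol with retention at C4, while the hindered tertiary alcohol should stay free.

Compound list
1 | (S)-(+)-terpinen-4-ol, (1S)-4-methyl-1-(propan-2-yl)cyclohex-3-en-1-ol | CC1=CC[C@](O)(C(C)C)CC1 | starting material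
2 | triethyl{[(1S)-4-methyl-1-(propan-2-yl)cyclohex-3-en-1-yl]oxy}silane | CC1=CC[C@](O[Si](CC)(CC)CC)(C(C)C)CC1 | intermediate
3 | (3S)-6-oxo-3-(propan-2-yl)-3-[(triethylsilyl)oxy]heptanal | CC(=O)CC[C@@](O[Si](CC)(CC)CC)(C(C)C)CC=O | intermediate
4 | (5R)-2-methyl-5-(propan-2-yl)-5-[(triethylsilyl)oxy]cyclopent-1-ene-1-carbaldehyde | O=CC1=C(C)CC[C@@]1(O[Si](CC)(CC)CC)C(C)C | intermediate
5 | (5R)-5-hydroxy-2-methyl-5-(propan-2-yl)cyclopent-1-ene-1-carbaldehyde | O=CC1=C(C)CC[C@@]1(O)C(C)C | intermediate
6 | [(diethylamino)diphenylsilyl][(5R)-5-hydroxy-2-methyl-5-(propan-2-yl)cyclopent-1-en-1-yl]methanol, both carbinol epimers | CCN(CC)[Si](c1ccccc1)(c1ccccc1)C(O)C1=C(C)CC[C@@]1(O)C(C)C | intermediate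
7 | (6aR)-4-methyl-2,2-diphenyl-6a-(propan-2-yl)-3,5,6,6a-tetrahydro-2H-cyclopenta[d][1,2]oxasilol-3-ol, both C3 epimers | CC(C)[C@]12CCC(C)=C1C(O)[Si](c1ccccc1)(c1ccccc1)O2 | intermediate
8 | (6aR)-4-methyl-2,2-diphenyl-6a-(propan-2-yl)-6,6a-dihydro-2H-cyclopenta[d][1,2]oxasilol-3(5H)-one, cyclic acylsilane | CC(C)[C@]12CCC(C)=C1C(=O)[Si](c1ccccc1)(c1ccccc1)O2 | intermediate
9 | 2-(trimethylsilyloxy)buta-1,3-diene | C=CC(=C)O[Si](C)(C)C | starting material
10 | lithium buta-1,3-dien-2-olate | C=CC(=C)[O-].[Li+] | intermediate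
11 | lithium (7a'R)-2-ethenyl-5'-methyl-2',2'-diphenyl-7a'-(propan-2-yl)-6',7'-dihydro-7a'H-spiro[cyclopropane-1,4'-cyclopenta[d][1,3,2]dioxasilin]-2-olate; ethenyl cis to the cyclopentene carbon, olate carbon on the isopropyl face | CC(C)[C@]12CCC(C)=C1[C@@]3(C[C@]3([O-])C=C)O[Si](c4ccccc4)(c4ccccc4)O2.[Li+] | intermediate
12 | (3R,8aR)-8a-methyl-3,4-[(diphenylsilanediyl)bis(oxy)]-3-(propan-2-yl)-2,3,5,7,8,8a-hexahydroazulen-6(1H)-one; C3a=C4 silyl enol ether, methyl cis to the C3 oxygen | CC(C)[C@]12CC[C@]3(C)CCC(=O)CC(=C13)O[Si](c4ccccc4)(c4ccccc4)O2 | intermediate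
13 | (3R,8aR)-8a-methyl-3,4-[(diphenylsilanediyl)bis(oxy)]-3-(propan-2-yl)-1,2,3,7,8,8a-hexahydroazulen-6-yl trifluoromethanesulfonate | CC(C)[C@]12CC[C@]3(C)CCC(OS(=O)(=O)C(F)(F)F)=CC(=C13)O[Si](c4ccccc4)(c4ccccc4)O2 | intermediate
14 | (3R,8aS)-6,8a-dimethyl-3,4-[(diphenylsilanediyl)bis(oxy)]-3-(propan-2-yl)-1,2,3,7,8,8a-hexahydroazulene | CC(C)[C@]12CC[C@]3(C)CCC(C)=CC(=C13)O[Si](c4ccccc4)(c4ccccc4)O2 | intermediate
15 | (3R,3aR,8aS)-3-hydroxy-6,8a-dimethyl-3-(propan-2-yl)-2,3,3a,7,8,8a-hexahydroazulen-4(1H)-one; trans ring fusion | O=C1C=C(C)CC[C@@]2(C)CC[C@@](O)(C(C)C)[C@H]12 | intermediate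
16 | (3R,3aS,4S,8aS)-6,8a-dimethyl-3-(propan-2-yl)-1,2,3,3a,4,7,8,8a-octahydroazulene-3,4-diol | O[C@H]1C=C(C)CC[C@@]2(C)CC[C@@](O)(C(C)C)[C@H]12 | intermediate
17 | 4-methoxybenzoyl chloride | COc1ccc(C(Cl)=O)cc1 | starting material
18 | (3R,3aS,4S,8aS)-3-hydroxy-6,8a-dimethyl-3-(propan-2-yl)-1,2,3,3a,4,7,8,8a-octahydroazulen-4-yl 4-methoxybenzoate | COc1ccc(C(=O)O[C@H]2C=C(C)CC[C@@]3(C)CC[C@@](O)(C(C)C)[C@H]23)cc1 | target

Total step count: 10. Longest linear sequence: 10 steps (1 → 18).

Steps most likely to fail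

Step 6. The cascade may stall after the 1,2-addition or after the silyl shift because the β-carbon is fully substituted, or the oxy-Cope rearrangement may proceed on the face next to the C3 oxygen and give the wrong configuration at C8a. The fallback forms the same two bonds stepwise; it sets out from 4 and returns at 15. Copper-catalysed conjugate addition (CuBr·SMe2, Me3SiCl, THF, −40 °C) of [2-(2-methyl-1,3-dioxolan-2-yl)ethyl]magnesium bromide F1 to enal 4, anti to the silyloxy group, should give 2-methyl-2-[2-(2-methyl-1,3-dioxolan-2-yl)ethyl]-5-(propan-2-yl)-5-[(triethylsilyl)oxy]cyclopentane-1-carbaldehyde F2 (C8–C8a bond). Ketal cleavage (pyridinium p-toluenesulfonate, wet acetone) and base-mediated aldol condensation (KOH, MeOH) should close C4–C5 to 8a-methyl-3-(propan-2-yl)-3-[(triethylsilyl)oxy]-2,3,3a,7,8,8a-hexahydroazulen-6(1H)-one F3. MeLi addition would give the tertiary allylic alcohol 6,8a-dimethyl-3-(propan-2-yl)-3-[(triethylsilyl)oxy]-1,2,3,3a,6,7,8,8a-octahydroazulen-6-ol F4. Oxidative 1,3-transposition with pyridinium chlorochromate would give the triethylsilyl ether of 15, F5, and HF·pyridine would give 15.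

Step 4. The lithium α-silyl alkoxide may undergo Brook rearrangement, or Si–O bond formation may occur between molecules instead of closing the ring. The fallback builds the C–Si bond by silyl migration from oxygen to carbon; it sets out from 5 and returns at 7. NaBH4/CeCl3 (MeOH, −20 °C) would reduce 5 to (1R)-2-(hydroxymethyl)-3-methyl-1-(propan-2-yl)cyclopent-2-en-1-ol F6. Ph2SiCl2/imidazole (DMF) would give the cyclic silylene acetal (7aR)-5-methyl-2,2-diphenyl-7a-(propan-2-yl)-4,6,7,7a-tetrahydrocyclopenta[d][1,3,2]dioxasiline F7. t-BuLi (THF, −78 °C) should deprotonate the allylic O–CH2 group, and a retro-[1,2]-Brook shift of silicon from oxygen to carbon contracts the ring to the lithium alkoxide of 7.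

Step 8. C-protonation at C3a may give the cis-fused ketone, and the base equilibration may be incomplete or move the alkene out of conjugation. The fallback sets C3a before the alkene exists; it sets out from 12 and returns at 15. Et3N·3HF (THF) would convert 12 into (3R,3aR,8aR)-3-hydroxy-8a-methyl-3-(propan-2-yl)hexahydroazulene-4,6(1H,5H)-dione F8, whose C3a can equilibrate through the C4 enol with no alkene to migrate. PhNTf2/Et3N should triflate the less hindered C6 oxygen to (3R,3aR,8aR)-3-hydroxy-8a-methyl-4-oxo-3-(propan-2-yl)-1,2,3,3a,4,7,8,8a-octahydroazulen-6-yl trifluoromethanesulfonate F9, and MeZnCl/Pd(PPh3)4 would then give 15.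

Further compounds
F1 | step 6 | [2-(2-methyl-1,3-dioxolan-2-yl)ethyl]magnesium bromide | CC1(CC[Mg]Br)OCCO1
F2 | step 6 | 2-methyl-2-[2-(2-methyl-1,3-dioxolan-2-yl)ethyl]-5-(propan-2-yl)-5-[(triethylsilyl)oxy]cyclopentane-1-carbaldehyde, configuration as in 15 | O=C[C@@H]1[C@@](C)(CCC2(C)OCCO2)CC[C@@]1(O[Si](CC)(CC)CC)C(C)C
F3 | step 6 | 8a-methyl-3-(propan-2-yl)-3-[(triethylsilyl)oxy]-2,3,3a,7,8,8a-hexahydroazulen-6(1H)-one, configuration as in 15 | O=C1C=C[C@@H]2[C@@](C)(CC1)CC[C@@]2(O[Si](CC)(CC)CC)C(C)C
F4 | step 6 | 6,8a-dimethyl-3-(propan-2-yl)-3-[(triethylsilyl)oxy]-1,2,3,3a,6,7,8,8a-octahydroazulen-6-ol, both C6 epimers | CC1(O)C=C[C@@H]2[C@@](C)(CC1)CC[C@@]2(O[Si](CC)(CC)CC)C(C)C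
F5 | step 6 | (3R,3aR,8aS)-6,8a-dimethyl-3-(propan-2-yl)-3-[(triethylsilyl)oxy]-2,3,3a,7,8,8a-hexahydroazulen-4(1H)-one | O=C1C=C(C)CC[C@@]2(C)CC[C@@](O[Si](CC)(CC)CC)(C(C)C)[C@H]12
F6 | step 4 | (1R)-2-(hydroxymethyl)-3-methyl-1-(propan-2-yl)cyclopent-2-en-1-ol | OCC1=C(C)CC[C@@]1(O)C(C)C
F7 | step 4 | (7aR)-5-methyl-2,2-diphenyl-7a-(propan-2-yl)-4,6,7,7a-tetrahydrocyclopenta[d][1,3,2]dioxasiline | CC(C)[C@]12CCC(C)=C1CO[Si](c1ccccc1)(c1ccccc1)O2
F8 | step 8 | (3R,3aR,8aR)-3-hydroxy-8a-methyl-3-(propan-2-yl)hexahydroazulene-4,6(1H,5H)-dione | O=C1CC(=O)CC[C@@]2(C)CC[C@@](O)(C(C)C)[C@H]12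
F9 | step 8 | (3R,3aR,8aR)-3-hydroxy-8a-methyl-4-oxo-3-(propan-2-yl)-1,2,3,3a,4,7,8,8a-octahydroazulen-6-yl trifluoromethanesulfonate | O=C1C=C(OS(=O)(=O)C(F)(F)F)CC[C@@]2(C)CC[C@@](O)(C(C)C)[C@H]12
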